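Compounds are numbered 1–16 in the order in which they appear in the steps; the full list with structures follows the last step.

## Analysis of the target

Target 16 is a neolignan of the phenylcoumaran type: a 2,3-dihydro-1-benzofuran whose benzo ring (ring A) carries OMe at C7 and a CH2CH2CO2Me chain at C5, whose C2 carries a 4-hydroxy-3,5-dimethoxyphenyl (syringyl) group and whose C3 carries CH2OH (C9). C2 (S) and C3 (R) are the only stereocentres; they are adjacent, and the aryl and hydroxymethyl groups are trans on the five-membered ring. The C2–O1 bond is a para-hydroxybenzyl aryl ether, so once the syringyl phenol is free, acid or base can open the ring through a quinone methide; the methyl ester and the primary alcohol further limit the late reagents. The synthesis is hard because the absolute configuration at C2 must be set next to an electron-rich aryl group, because the trans relation must be secured at C3, which cannot be epimerised once C9 is an alcohol, and because two carboxyl-derived carbons (C9 and the chain ester) end at different oxidation levels. The plan rests on the substitution at C3, which is bonded to ring A carbon C3a and to the one-carbon unit C9. This is the pattern left when the ring A carbon of a 2-arylchroman-4-one moves from the carbonyl carbon to the neighbouring CH2 and the carbonyl carbon is pushed out of the ring at the ester level. The dihydrofuran ring, the C3–C3a bond and the C3 stereocentre can therefore all come from a (2S)-flavanone that has a single stereocentre.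

## Retrosynthetic reasoning

**16 from 15 (O–S bond).** The free phenol is unmasked last. In 15 it is an aryl sulfonate, which keeps the C2–O1 benzylic ether from opening through a quinone methide during the route and keeps the C2 aryl ring electron-poor. The forward step must cleave the S–O bond reductively without touching the methyl ester, the alcohol or C2.

**15 from 14, and 14 from 12 and 13 (C5–C bond of the chain).** The chain is cut at the aryl carbon. C5 is para to O1, where a bromine can be placed at the outset by simple electrophilic substitution, and a bromide is inert until a Heck reaction with 13 is wanted. Bringing the chain ester in only after C9 has been reduced means the two esters never coexist and need not be told apart. The forward steps are vinylation of the bromide and saturation of the new alkene.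

**12 from 11 (oxidation level of C9).** The hydroxymethyl group is traced to the methyl ester of 11. At this stage it is the only ester in the molecule, so a plain hydride reduction suffices; nothing at C2 or C3 is broken.

**11 from 8 (C3–C3a bond; the key disconnection).** Cutting C3–C3a and reconnecting C3a to the carboxyl carbon re-expands the five-membered ring to the chroman-4-one 8. This removes one stereocentre from the problem, because C3 is then derived from C2 by a stereospecific migration, and it leaves ring A intact from the start. The forward reaction must oxidise the carbon next to the ketone, make ring A migrate to it, and deliver the expelled carbonyl carbon as a methyl ester trans to the aryl group.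

**8 from 4 and 7 (C2–aryl bond).** The flavanone is cut between C2 and the syringyl ring, giving the flat chromone 4 and the arylboronic acid 7. The forward step is a catalytic enantioselective conjugate addition, which makes the route convergent and sets C2 from a chiral ligand, not from a stoichiometric auxiliary.

**4 from 2 from 1, and 7 from 6 from 5.** The chromone is an ortho-hydroxyacetophenone plus one carbon; its bromine goes in first, para to the phenol of 1. The boronic acid arises from the phenol boronate 5 by sulfonylation to 6 and release of the boronic acid.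

## Alternatives that were turned down

**Alternative 1: aryl radical 5-exo cyclisation with oxygen capture at C9.** The cuts are C3–C3a and C9–O. Iodide A2, an aryl ether of an enantioenriched 1-arylallyl alcohol, would be treated with Bu3SnH and TEMPO. The ring A radical attacks the inner alkene carbon 5-exo, and the primary C9 radical is caught by the nitroxide to give A1.
- For: one step makes the ring, C3 and the C9–O bond. C9 never passes through an ester, so the propanoate chain can be present from the start. C2 is not touched.
- Against: C2 in A2 is at once benzylic to an electron-rich ring, allylic and attached to an aryloxy leaving group. Making that ether enantiopure on a phenol flanked by iodine and OMe (Mitsunobu or allylic substitution) invites ionisation and SN2′ attack, and the ether can racemise the same way.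
- Against: C3 is set only by 1,2-induction in the cyclisation transition state. Trans is expected but need not be high, and a wrong epimer cannot be corrected because C3–H is not acidic in A1.
- Against: the stannane competes with TEMPO for the C9 radical and is consumed by it. N–O cleavage and debenzylation follow.
- Comparison: this alternative is stronger in that it delivers C9 already oxygenated and needs no late chain installation. The chosen route offers C3 from a stereospecific shift that is also the thermodynamic outcome, and C2 from a catalytic addition to a flat chromone.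

**Alternative 2: pyridazine–alkyne cycloaddition building ring A and the furan together.** The cuts are C3a–C7a and C4–C5, so ring A is made de novo. Heating the alkynyl pyridazinyl ether A4 would add the terminal alkyne across the two carbon termini of the diazine; loss of N2 aromatises ring A and gives A3.
- For: both stereocentres are set in an acyclic precursor and the thermal step creates none. The tether fixes the substitution pattern of ring A without ambiguity.
- Against: 1,2-diazines are weak azadienes, and this one carries two donor oxygens. Temperatures near 200 °C are to be expected, at which the propargylic C3–H can isomerise (alkyne to allene, which would scramble C3) and the benzylic heteroaryl ether can eliminate.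
- Against: A4 needs an anti 1-aryl-2-ethynyl-1,3-diol with two controlled stereocentres and a regioselective substitution on a dichlorodiazine. Afterwards an aryl chloride, a poorer Heck partner than a bromide, must still be turned into the propanoate and two protecting groups removed.
- Comparison: its one advantage is that stereochemistry is independent of ring formation. It is clearly longer and thermally harsher; the chosen route buys ring A ready-made.

**Alternative 3: ortho-quinone methide plus chiral sulfur ylide [4+1].** The cuts are C2–C3 and O1–C2. Cs2CO3 would release an ortho-quinone methide from sulfone A6 and the ylide from a chiral sulfonium salt such as A7 (used as one antipode; the matching one would have to be found). The ylide carbon adds to the methide carbon and the phenoxide displaces the sulfide, giving A5.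
- For: it is the most convergent plan. Ring and both stereocentres form in one step, the chain is already in place, and A5 is two deprotections from the target. On convergence and step count it equals or betters the chosen route.
- Against: the methide carbon carries CH2OTBS, not an aryl group. Such alkyl-substituted methides tautomerise easily to ortho-vinylphenols, and high selectivity in this annulation is tied to aryl-substituted methides.
- Against: the absolute configuration depends on a stoichiometric chiral sulfide whose facial control over a semi-stabilised benzyl ylide is substrate-dependent, and the electron-rich benzylsulfonium salt can ionise. A6 needs its own multi-step preparation.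
- Comparison: the chosen route offers in its place two separate, individually established control events (a catalytic enantioselective addition for C2, a stereospecific migration with thermodynamic backing for C3).

Key step: step 6

Remark on the chemistry: the sense of induction of the t-BuPyOx–palladium aryl insertion is assumed to follow the model for cyclic enones, by which the (R) ligand should give the 2S flavanone; phenol boronate 5 is taken as a catalogue compound.

## Route

Step 1
Reactants: 1 1-(2-hydroxy-3-methoxyphenyl)ethanone
Product: 2 1-(5-bromo-2-hydroxy-3-methoxyphenyl)ethanone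
Conditions: NBS (1.05 equiv), MeCN, 0 °C to rt
Reagents that add atoms: N-bromosuccinimide, O=C1CCC(=O)N1Br
Why: Electrophilic aromatic bromination; the phenolic OH directs to its para position (C5), which is also meta to the deactivating acetyl group, and both ortho positions of the OH are occupied.

Step 2
Reactants: 2 1-(5-bromo-2-hydroxy-3-methoxyphenyl)ethanone
Product: 4 6-bromo-8-methoxy-4H-chromen-4-one, via enaminone 3 (not isolated)
Conditions: Me2NCH(OMe)2, toluene, 100 °C; then conc. HCl, CH2Cl2, 40 °C
Reagents that add atoms: N,N-dimethylformamide dimethyl acetal, COC(OC)N(C)C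
Why: Condensation of the methyl ketone with the amide acetal gives enaminone 3; acid then promotes addition of the phenol to the enaminone carbon and loss of dimethylamine (enaminone route to chromones).

Step 3
Reactants: 5 2,6-dimethoxy-4-(4,4,5,5-tetramethyl-1,3,2-dioxaborolan-2-yl)phenol
Product: 6 2,6-dimethoxy-4-(4,4,5,5-tetramethyl-1,3,2-dioxaborolan-2-yl)phenyl 4-methylbenzenesulfonate
Conditions: TsCl, Et3N, DMAP (cat.), CH2Cl2, 0 °C to rt
Reagents that add atoms: p-toluenesulfonyl chloride, Cc1ccc(S(=O)(=O)Cl)cc1
Why: Sulfonylation of the phenol under nucleophilic catalysis by DMAP; the pinacol boronate is inert to amine base and sulfonyl chloride. The sulfonate masks the phenol and lowers the electron density of this ring for the key step.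

Step 4
Reactants: 6 2,6-dimethoxy-4-(4,4,5,5-tetramethyl-1,3,2-dioxaborolan-2-yl)phenyl 4-methylbenzenesulfonate
Product: 7 [3,5-dimethoxy-4-(4-methylbenzenesulfonyloxy)phenyl]boronic acid
Conditions: NaIO4, NH4OAc, acetone/H2O, rt
Reagents that add atoms: water, O
Why: Periodate cleaves the pinacol released in the hydrolysis equilibrium and so drives the boronate ester to the free boronic acid, the species that transmetalates in step 5; the aryl sulfonate is inert to periodate.

Step 5
Reactants: 4 6-bromo-8-methoxy-4H-chromen-4-one; 7 [3,5-dimethoxy-4-(4-methylbenzenesulfonyloxy)phenyl]boronic acid (2 equiv)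
Product: 8 (2S)-6-bromo-8-methoxy-2-[3,5-dimethoxy-4-(tosyloxy)phenyl]chroman-4-one
Conditions: Pd(OCOCF3)2 (5 mol %), (R)-t-BuPyOx (6 mol %), NH4PF6 (30 mol %), H2O (5 equiv), ClCH2CH2Cl, 60 °C
Reagents that add atoms: none
Why: Enantioselective conjugate addition of an arylboronic acid to a chromone under cationic divalent palladium/pyridine-oxazoline catalysis: transmetalation, insertion of C2=C3 into the aryl–palladium bond and protonolysis of the palladium enolate by water, with no zerovalent palladium on the cycle, so the C–Br bond and the sulfonate are spared. C2 is set by the ligand; on the model for cyclic enones the tert-butyl group of the (R) ligand should send the aryl group to the face that gives 2S. The configuration of 8 can be verified at this stage by comparing its circular dichroism spectrum with that of known (2S)-flavanones.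

Step 6
Reactants: 8 (2S)-6-bromo-8-methoxy-2-[3,5-dimethoxy-4-(tosyloxy)phenyl]chroman-4-one
Product: 11 methyl (2S,3S)-5-bromo-7-methoxy-2-[3,5-dimethoxy-4-(tosyloxy)phenyl]-2,3-dihydro-1-benzofuran-3-carboxylate (2,3-trans), via enol ether 9 (not isolated), via alpha-iodanyl ketal 10 (not isolated)
Conditions: PhI(OAc)2 (1.2 equiv), conc. H2SO4 (0.5 equiv), HC(OMe)3, rt
Reagents that add atoms: trimethyl orthoformate, COC(OC)OC
Why: Acid and the orthoformate convert the ketone of 8 into methyl enol ether 9; PhI(OAc)2 then adds as an electrophile at C3 on the face opposite the C2 aryl group while methanol caps C4, giving ketal 10 with the C3–I bond antiperiplanar to the C4–C4a bond. Loss of iodobenzene from the trivalent iodine centre is accompanied by a 1,2-shift of ring A carbon C4a from C4 to C3, which forms the C3–C3a bond with inversion at C3 and leaves C4 as a dimethoxycarbenium ion that is demethylated to the methyl ester. The closest known reaction type is the oxidative ring contraction of flavanones to methyl trans-2-aryl-2,3-dihydrobenzofuran-3-carboxylates with trivalent iodine reagents or Tl(NO3)3 in trimethyl orthoformate, a cyclic case of the 1,2-aryl shift of alpha-functionalised aryl ketone ketals. The dihydrofuran ring is closed by contraction of the pyranone ring (a semipinacol-type shift), not by a cyclisation, so no exo/endo ring-closure mode applies. The new stereocentre C3 is controlled by C2: anti addition of iodine followed by invertive migration places CO2Me trans to the aryl group, and trans is also the thermodynamic arrangement, so any erosion can be corrected by equilibration. The step needs migration of ring A in preference to migration of the C2 aryl group or loss of the C2 hydrogen; ring A is favoured because its migrating carbon is ortho to the ring oxygen, and the tosyloxy group makes the syringyl ring a poor migrating group that is also hard to oxidise. C2 takes no part and keeps its configuration.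

Step 7
Reactants: 11 methyl (2S,3S)-5-bromo-7-methoxy-2-[3,5-dimethoxy-4-(tosyloxy)phenyl]-2,3-dihydro-1-benzofuran-3-carboxylate
Product: 12 4-[(2S,3R)-5-bromo-3-(hydroxymethyl)-7-methoxy-2,3-dihydro-1-benzofuran-2-yl]-2,6-dimethoxyphenyl 4-methylbenzenesulfonate
Conditions: LiBH4, THF, 0 °C to rt
Reagents that add atoms: none
Why: Chemoselective hydride reduction of the only ester; aryl bromide and aryl sulfonate are inert, and the weakly basic medium should neither epimerise C3 nor open the ring by beta-elimination of the aryloxide. No bond at C2 or C3 is broken; the descriptor at C3 changes from S to R only because CH2OH ranks below C2 whereas CO2Me ranked above it.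

Step 8
Reactants: 12 4-[(2S,3R)-5-bromo-3-(hydroxymethyl)-7-methoxy-2,3-dihydro-1-benzofuran-2-yl]-2,6-dimethoxyphenyl 4-methylbenzenesulfonate; 13 methyl acrylate
Product: 14 methyl (E)-3-[(2S,3R)-3-(hydroxymethyl)-7-methoxy-2-[3,5-dimethoxy-4-(tosyloxy)phenyl]-2,3-dihydro-1-benzofuran-5-yl]prop-2-enoate
Conditions: Pd(OAc)2 (5 mol %), P(o-tol)3 (10 mol %), Et3N, DMF, 100 °C
Reagents that add atoms: none
Why: Heck reaction: oxidative addition of zerovalent palladium into the C5–Br bond, insertion of the acrylate and beta-hydride elimination give the E cinnamate. The aryl sulfonate does not undergo oxidative addition with this triarylphosphine catalyst, and the primary alcohol needs no protection.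

Step 9
Reactants: 14 methyl (E)-3-[(2S,3R)-3-(hydroxymethyl)-7-methoxy-2-[3,5-dimethoxy-4-(tosyloxy)phenyl]-2,3-dihydro-1-benzofuran-5-yl]prop-2-enoate
Product: 15 methyl 3-[(2S,3R)-3-(hydroxymethyl)-7-methoxy-2-[3,5-dimethoxy-4-(tosyloxy)phenyl]-2,3-dihydro-1-benzofuran-5-yl]propanoate
Conditions: H2 (1 atm), 10% Pd/C, EtOAc, rt
Reagents that add atoms: none
Why: Heterogeneous hydrogenation of the conjugated alkene; under neutral conditions at atmospheric pressure the benzylic C2–O1 bond and the aryl sulfonate should survive.

Step 10
Reactants: 15 methyl 3-[(2S,3R)-3-(hydroxymethyl)-7-methoxy-2-[3,5-dimethoxy-4-(tosyloxy)phenyl]-2,3-dihydro-1-benzofuran-5-yl]propanoate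
Product: 16 methyl 3-[(2S,3R)-2-(4-hydroxy-3,5-dimethoxyphenyl)-3-(hydroxymethyl)-7-methoxy-2,3-dihydro-1-benzofuran-5-yl]propanoate
Conditions: Mg turnings, MeOH, rt (ultrasound); aq. NH4Cl work-up
Reagents that add atoms: none
Why: Single-electron reduction by magnesium in methanol cleaves the S–O bond of the aryl sulfonate to the phenoxide and a sulfinate. The solvent is methanol, so the methyl ester cannot be exchanged, and neither stereocentre is involved.

## Compound list

1 | 1-(2-hydroxy-3-methoxyphenyl)ethanone | CC(=O)c1cccc(OC)c1O | starting material
2 | 1-(5-bromo-2-hydroxy-3-methoxyphenyl)ethanone | CC(=O)c1cc(Br)cc(OC)c1O | intermediate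
3 | (E)-1-(5-bromo-2-hydroxy-3-methoxyphenyl)-3-(dimethylamino)prop-2-en-1-one | CN(C)/C=C/C(=O)c1cc(Br)cc(OC)c1O | intermediate
4 | 6-bromo-8-methoxy-4H-chromen-4-one | O=c1ccoc2c(OC)cc(Br)cc12 | intermediate
5 | 2,6-dimethoxy-4-(4,4,5,5-tetramethyl-1,3,2-dioxaborolan-2-yl)phenol | COc1cc(B2OC(C)(C)C(C)(C)O2)cc(OC)c1O | starting material
6 | 2,6-dimethoxy-4-(4,4,5,5-tetramethyl-1,3,2-dioxaborolan-2-yl)phenyl 4-methylbenzenesulfonate | COc1cc(B2OC(C)(C)C(C)(C)O2)cc(OC)c1OS(=O)(=O)c1ccc(C)cc1 | intermediate
7 | [3,5-dimethoxy-4-(4-methylbenzenesulfonyloxy)phenyl]boronic acid | COc1cc(B(O)O)cc(OC)c1OS(=O)(=O)c1ccc(C)cc1 | intermediate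
8 | (2S)-6-bromo-8-methoxy-2-[3,5-dimethoxy-4-(tosyloxy)phenyl]chroman-4-one | O=C1C[C@@H](c2cc(OC)c(OS(=O)(=O)c3ccc(C)cc3)c(OC)c2)Oc2c(OC)cc(Br)cc21 | intermediate
9 | (2S)-6-bromo-4,8-dimethoxy-2-[3,5-dimethoxy-4-(tosyloxy)phenyl]-2H-chromene | COC1=C[C@@H](c2cc(OC)c(OS(=O)(=O)c3ccc(C)cc3)c(OC)c2)Oc2c(OC)cc(Br)cc21 | intermediate
10 | (2R,3R)-3-[acetoxy(phenyl)iodanyl]-6-bromo-4,4,8-trimethoxy-2-[3,5-dimethoxy-4-(tosyloxy)phenyl]chromane, iodine trans to the C2 aryl group | COC1(OC)[C@H](I(OC(C)=O)c2ccccc2)[C@@H](c2cc(OC)c(OS(=O)(=O)c3ccc(C)cc3)c(OC)c2)Oc2c(OC)cc(Br)cc21 | intermediate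
11 | methyl (2S,3S)-5-bromo-7-methoxy-2-[3,5-dimethoxy-4-(tosyloxy)phenyl]-2,3-dihydro-1-benzofuran-3-carboxylate (trans) | Brc1cc(OC)c2c(c1)[C@H](C(=O)OC)[C@@H](c1cc(OC)c(OS(=O)(=O)c3ccc(C)cc3)c(OC)c1)O2 | intermediate
12 | 4-[(2S,3R)-5-bromo-3-(hydroxymethyl)-7-methoxy-2,3-dihydro-1-benzofuran-2-yl]-2,6-dimethoxyphenyl 4-methylbenzenesulfonate | Brc1cc(OC)c2c(c1)[C@H](CO)[C@@H](c1cc(OC)c(OS(=O)(=O)c3ccc(C)cc3)c(OC)c1)O2 | intermediate
13 | methyl acrylate | C=CC(=O)OC | starting material
14 | methyl (E)-3-[(2S,3R)-3-(hydroxymethyl)-7-methoxy-2-[3,5-dimethoxy-4-(tosyloxy)phenyl]-2,3-dihydro-1-benzofuran-5-yl]prop-2-enoate | COC(=O)/C=C/c1cc(OC)c2c(c1)[C@H](CO)[C@@H](c1cc(OC)c(OS(=O)(=O)c3ccc(C)cc3)c(OC)c1)O2 | intermediate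
15 | methyl 3-[(2S,3R)-3-(hydroxymethyl)-7-methoxy-2-[3,5-dimethoxy-4-(tosyloxy)phenyl]-2,3-dihydro-1-benzofuran-5-yl]propanoate | COC(=O)CCc1cc(OC)c2c(c1)[C@H](CO)[C@@H](c1cc(OC)c(OS(=O)(=O)c3ccc(C)cc3)c(OC)c1)O2 | intermediate
16 | methyl 3-[(2S,3R)-2-(4-hydroxy-3,5-dimethoxyphenyl)-3-(hydroxymethyl)-7-methoxy-2,3-dihydro-1-benzofuran-5-yl]propanoate | COC(=O)CCc1cc(OC)c2c(c1)[C@H](CO)[C@@H](c1cc(OC)c(O)c(OC)c1)O2 | target

## Step count and least certain steps

Total step count: 10. Longest linear sequence: 8 steps (steps 1, 2, 5, 6, 7, 8, 9, 10 from 1; the branch from 5 through steps 3 and 4 is equally long).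

**Step 6 (key step).** The aryl shift of ring A may be outrun by migration of the C2 aryl group or by loss of the C2 hydrogen. Both are opened by the same iodanyl intermediate, and both lead to cations stabilised by O1 or to conjugation with the carbonyl group. In addition, the strong acid may open the pyranone ring by retro-oxa-Michael reaction and erode the configuration at C2, and trans selectivity at C3 may be incomplete. Fallback, from 8 back to 11: the one-pot oxidation is split into isolable stages with bromide as the leaving group. Bromination of 8 with PhNMe3Br3 in THF should give the 2,3-trans alpha-bromo ketone F1. Ketalisation (HC(OMe)3, MeOH, TsOH) gives the bromo dimethyl ketal F2. ZnBr2 in toluene at 90 °C (or AgBF4 in MeOH) then triggers the same 1,2-shift of ring A with inversion at C3 and returns to 11. This is the established Lewis-acid-promoted aryl migration of alpha-halo ketals, and each stage can be controlled separately.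

**Step 5.** Protodeboronation of 7 may outpace insertion. Adventitious zerovalent palladium may insert into the C–Br bond of 4. Facial discrimination may be insufficient or of the opposite sense, since the model is carried over from carbocyclic enones. Fallback, from 2 to 8: syringaldehyde F3 is tosylated (TsCl, Et3N, DMAP) to the aldehyde tosylate F4. Claisen–Schmidt condensation of 2 with F4 (KOH, EtOH, rt) gives the 2′-hydroxychalcone F5. NaOAc in refluxing EtOH closes it by oxa-Michael addition to the racemic flavanone F6, and preparative chromatography on a cellulose tris(3,5-dimethylphenylcarbamate) phase delivers 8. This trades the asymmetric catalysis for a metal-free construction and a resolution.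

**Step 8.** Oxidative addition at the electron-rich bromide (para to O1) may be slow, so that the catalyst decays to palladium black at 100 °C, and the primary alcohol may add to the acrylate under the basic conditions. Fallback, from 12 to 15: Negishi coupling of 12 with the zinc homoenolate bromo(3-methoxy-3-oxopropyl)zinc F7 (from methyl 3-bromopropanoate, Zn dust and LiCl in THF; excess to allow for the free hydroxyl) with Pd(OAc)2/SPhos in THF at rt to 50 °C. This installs the saturated chain directly and rejoins the route at 15, bypassing 14 and the hydrogenation.

**Step 10.** The S–O cleavage may stall, because the sulfonate is flanked by two methoxy groups and the magnesium surface passivates. Once the phenoxide is free, the basic methoxide medium may open the para-hydroxybenzyl ether through a quinone methide and epimerise C2. Fallback, from 15 to 16: KOH in MeOH/H2O at 60 °C cleaves both the sulfonate and the ester to the phenolic hydroxy acid F8 (the same ring-opening risk applies and sets the upper limit on temperature). Fischer esterification (MeOH, catalytic HCl generated from AcCl, rt) then restores the methyl ester and gives 16.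

## Further compounds

F1 | step 6 | (2R,3R)-3,6-dibromo-8-methoxy-2-[3,5-dimethoxy-4-(tosyloxy)phenyl]chroman-4-one (2,3-trans) | O=C1[C@H](Br)[C@@H](c2cc(OC)c(OS(=O)(=O)c3ccc(C)cc3)c(OC)c2)Oc2c(OC)cc(Br)cc21
F2 | step 6 | (2R,3R)-3,6-dibromo-4,4,8-trimethoxy-2-[3,5-dimethoxy-4-(tosyloxy)phenyl]chromane (2,3-trans) | COC1(OC)[C@H](Br)[C@@H](c2cc(OC)c(OS(=O)(=O)c3ccc(C)cc3)c(OC)c2)Oc2c(OC)cc(Br)cc21
F3 | step 5 | 4-hydroxy-3,5-dimethoxybenzaldehyde (syringaldehyde) | COc1cc(C=O)cc(OC)c1O
F4 | step 5 | 4-formyl-2,6-dimethoxyphenyl 4-methylbenzenesulfonate | COc1cc(C=O)cc(OC)c1OS(=O)(=O)c1ccc(C)cc1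
F5 | step 5 | (E)-1-(5-bromo-2-hydroxy-3-methoxyphenyl)-3-[3,5-dimethoxy-4-(tosyloxy)phenyl]prop-2-en-1-one | O=C(/C=C/c1cc(OC)c(OS(=O)(=O)c2ccc(C)cc2)c(OC)c1)c1cc(Br)cc(OC)c1O
F6 | step 5 | racemic 6-bromo-8-methoxy-2-[3,5-dimethoxy-4-(tosyloxy)phenyl]chroman-4-one | O=C1CC(c2cc(OC)c(OS(=O)(=O)c3ccc(C)cc3)c(OC)c2)Oc2c(OC)cc(Br)cc21
F7 | step 8 | bromo(3-methoxy-3-oxopropyl)zinc | COC(=O)CC[Zn]Br
F8 | step 10 | 3-[(2S,3R)-2-(4-hydroxy-3,5-dimethoxyphenyl)-3-(hydroxymethyl)-7-methoxy-2,3-dihydro-1-benzofuran-5-yl]propanoic acid | OC(=O)CCc1cc(OC)c2c(c1)[C@H](CO)[C@@H](c1cc(OC)c(O)c(OC)c1)O2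
A1 | alternative 1 | methyl 3-[(2S,3R)-2-(4-benzyloxy-3,5-dimethoxyphenyl)-7-methoxy-3-[(2,2,6,6-tetramethylpiperidin-1-yl)oxymethyl]-2,3-dihydrobenzofuran-5-yl]propanoate | COC(=O)CCc1cc(OC)c2c(c1)[C@H](CON1C(C)(C)CCCC1(C)C)[C@@H](c1cc(OC)c(OCc3ccccc3)c(OC)c1)O2
A2 | alternative 1 | methyl 3-{4-[(1S)-1-(4-benzyloxy-3,5-dimethoxyphenyl)prop-2-enoxy]-3-iodo-5-methoxyphenyl}propanoate | COC(=O)CCc1cc(I)c(O[C@@H](C=C)c2cc(OC)c(OCc3ccccc3)c(OC)c2)c(OC)c1
A3 | alternative 2 | (2S,3R)-2-(4-benzyloxy-3,5-dimethoxyphenyl)-5-chloro-3-(tert-butyldimethylsilyloxymethyl)-7-methoxy-2,3-dihydrobenzofuran | Clc1cc(OC)c2c(c1)[C@H](CO[Si](C)(C)C(C)(C)C)[C@@H](c1cc(OC)c(OCc3ccccc3)c(OC)c1)O2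
A4 | alternative 2 | 3-{[(1S,2R)-1-(4-benzyloxy-3,5-dimethoxyphenyl)-2-(tert-butyldimethylsilyloxymethyl)but-3-yn-1-yl]oxy}-6-chloro-4-methoxypyridazine | C#C[C@H](CO[Si](C)(C)C(C)(C)C)[C@@H](c1cc(OC)c(OCc2ccccc2)c(OC)c1)Oc1nnc(Cl)cc1OC
A5 | alternative 3 | methyl 3-[(2S,3R)-2-(4-benzyloxy-3,5-dimethoxyphenyl)-3-(tert-butyldimethylsilyloxymethyl)-7-methoxy-2,3-dihydrobenzofuran-5-yl]propanoate | COC(=O)CCc1cc(OC)c2c(c1)[C@H](CO[Si](C)(C)C(C)(C)C)[C@@H](c1cc(OC)c(OCc3ccccc3)c(OC)c1)O2
A6 | alternative 3 | methyl 3-{3-[2-(tert-butyldimethylsilyloxy)-1-(4-methylbenzenesulfonyl)ethyl]-4-hydroxy-5-methoxyphenyl}propanoate (racemic) | COC(=O)CCc1cc(OC)c(O)c(C(CO[Si](C)(C)C(C)(C)C)S(=O)(=O)c2ccc(C)cc2)c1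
A7 | alternative 3 | trans-1-[(4-benzyloxy-3,5-dimethoxyphenyl)methyl]-2,5-dimethylthiolan-1-ium tetrafluoroborate (one antipode, drawn without its configuration) | CC1CCC(C)[S+]1Cc1cc(OC)c(OCc2ccccc2)c(OC)c1.F[B-](F)(F)F
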